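**Retrosynthetic overview**
1. Target ⇐ TES removal and double angeloylation of epoxy triol 19 ⇐ hydroxyl-directed epoxidation and Luche reduction of hydroxy enone 17.
2. 17 ⇐ 1,6-borylation/oxidation of dienone 14 ⇐ dehydrogenation of the cis-fused hydroazulenone 13.
3. Key step: 13 ⇐ epoxy ketone 10 in one flask. A cyclohexene is expanded to the cycloheptene by a cationic 1,2-shift onto the exocyclic tertiary carbon (the laboratory counterpart of bisabolyl → daucyl), then the cyclopentane is closed across C4–C5 by a carbonyl-ene reaction.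
4. 10 ⇐ Shi epoxidation and oxidation of diene diol 8 ⇐ alkenyllithium (from iodide 5) + 5-methylcyclohex-2-enone 6; 5 ⇐ propynyllithium + isopropyloxirane.
5. Ring order: six-membered ring bought, seven-membered ring by ring expansion, five-membered ring last.

Assumption: the SMILES is read literally; it encodes a cis-fused daucane (C1-methyl and C5-H on the same face), (1S,2S,4R,5S,6S,8S,9R,10R), with both esters as (Z)-2-methylbut-2-enoates (angelates).
Notation: bicyclic compounds carry daucane numbering (C1 = methyl-bearing ring-fusion carbon, C2–C4 = cyclopentane with isopropyl on C4, C5 = ring-fusion CH, C6–C10 = cycloheptane with methyl on C8); β is the face of the C1 methyl.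
Racemic 6 is bought; stereocentres that later become sp2 (the carbinol carbons in 3–11 and the ring-methyl carbon up to 13) are carried as mixtures.

**Step 1**
Reactants: 1 2-(propan-2-yl)oxirane (racemic); 2 1-propynyllithium
Product: 3 2-methylhept-5-yn-3-ol (racemic)
Conditions: 2, BF3·OEt2, THF, −78 °C; then 1, −78 °C; aq. NH4Cl
Reagents that add atoms: none
Why: BF3-assisted alkynylation of a terminal epoxide (Yamaguchi–Hirao) opens the oxirane at the unhindered CH2; the carbinol stereocentre is irrelevant because it is oxidised in step 5.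

**Step 2**
Reactants: 3 2-methylhept-5-yn-3-ol
Product: 5 (E)-6-iodo-2-methylhept-5-en-3-ol, via alkenylzirconocene 4 (not isolated)
Conditions: Cp2Zr(H)Cl (2.5 equiv), THF, 23 → 45 °C; then I2, 0 °C
Reagents that add atoms: iodine, II
Why: Schwartz hydrozirconation adds Zr–H syn and, after equilibration with excess reagent, leaves zirconium on the less hindered methyl-bearing carbon, so iodinolysis with retention gives the (E)-iodoalkene that later fixes the trans epoxide.

**Step 3**
Reactants: 5 (E)-6-iodo-2-methylhept-5-en-3-ol; 6 5-methylcyclohex-2-en-1-one (racemic)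
Product: 8 1-[(E)-5-hydroxy-6-methylhept-2-en-2-yl]-5-methylcyclohex-2-en-1-ol (diastereomer mixture), via dilithio alkenyl alkoxide 7 (not isolated)
Conditions: 5, t-BuLi (3.1 equiv), Et2O, −78 °C; then 6, −78 → −40 °C; aq. NH4Cl
Reagents that add atoms: none
Why: Lithium–iodine exchange with retention of alkene geometry and 1,2-addition of the alkenyllithium to the enone give the tertiary allylic alcohol; its three stereocentres are left as mixtures because each becomes sp2 in steps 5–7.

**Step 4**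
Reactants: 8 diene diol
Product: 9 1-[(2R,3S)-3-(2-hydroxy-3-methylbutyl)-2-methyloxiran-2-yl]-5-methylcyclohex-2-en-1-ol
Conditions: ent-Shi ketone (L-fructose-derived, 30 mol %), KHSO5 (Oxone), K2CO3, Bu4NHSO4, MeCN/(MeO)2CH2/aq. Na2B4O7 buffer (pH 10.5), 0 °C
Reagents that add atoms: potassium peroxymonosulfate KHSO5, [K+].[O-]S(=O)(=O)OO
Why: Shi asymmetric epoxidation attacks the trisubstituted (E)-alkene much faster than the cis-disubstituted ring alkene and sets the future C1 and C2 by reagent control (spiro transition state); the adjacent carbinol carbon has two similar ring arms, so it should bias the face little.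

**Step 5**
Reactants: 9 epoxy diol
Product: 10 1-[(2S,3R)-3-(1-hydroxy-5-methylcyclohex-2-en-1-yl)-3-methyloxiran-2-yl]-3-methylbutan-2-one
Conditions: Dess–Martin periodinane, NaHCO3, CH2Cl2, 0 °C → rt
Reagents that add atoms: none
Why: Dess–Martin oxidation touches only the secondary alcohol, under buffered conditions that spare the β,γ-epoxy ketone and the tertiary allylic alcohol.

**Step 6 (key step)**
Reactants: 10 epoxy ketone
Product: 13 4α-hydroxy-2β-(triethylsilyloxy)-5β-H-dauc-6-en-10-one (C8 epimers), via epoxy silyl ether 11 (not isolated), via cycloheptenone silyl ether 12 (not isolated)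
Conditions: TESOTf (1.3 equiv), 2,6-lutidine (1.1 equiv), CH2Cl2, −78 °C; then Me2AlCl (4 equiv), −78 → 0 °C; aq. Rochelle salt (KNaC4H4O6)
Reagents that add atoms: triethylsilyl trifluoromethanesulfonate, CC[Si](CC)(CC)OS(=O)(=O)C(F)(F)F
Why: Proposed new method: the silyl triflate silylates the carbinol and then activates the epoxide, so the ring alkenyl carbon C5 shifts from C10 to the tertiary epoxide carbon C1 anti to the breaking C–O bond (semipinacol ring expansion, inversion at C1, retention at C2, carbinol → C10 ketone, the exocyclic cationic carbon being inserted into the six-membered ring as in the bisabolyl → daucyl step), and Me2AlCl then promotes an intramolecular carbonyl-ene reaction of the isopropyl ketone with the new ring alkene, where the tether on C1 enforces cis fusion (5β-H) and the six-centre hydrogen transfer from C7 puts the C4 oxygen on the α-face; the closest known reactions are silyl-triflate semipinacol rearrangements of epoxy alcohols (Suzuki–Tsuchihashi, Jung) and alkylaluminium-halide ketone-ene cyclisations (Snider), here combined in one flask.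

**Step 7**
Reactants: 13 hydroazulenone
Product: 14 4α-hydroxy-2β-(triethylsilyloxy)-5β-H-dauca-6,8-dien-10-one
Conditions: IBX (2.5 equiv), 4-methoxypyridine N-oxide, DMSO, 25 → 45 °C
Reagents that add atoms: none
Why: IBX α,β-dehydrogenation (Nicolaou) can only proceed toward C9 because C1 is quaternary; it gives the linear dienone and removes the C8 stereocentre.

**Step 8**
Reactants: 14 dienone
Product: 17 4α,6β-dihydroxy-2β-(triethylsilyloxy)dauc-8-en-10-one, via allylic boronate 15 (not isolated), via conjugated boronate 16 (not isolated)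
Conditions: B2pin2 (1.2 equiv), CuCl (5 mol %), Xantphos (5 mol %), NaOt-Bu (10 mol %), MeOH (2 equiv), THF, 0 °C → rt; DBU (0.3 equiv), rt; then NaBO3·4H2O, THF/H2O, 0 °C → rt
Reagents that add atoms: bis(pinacolato)diboron, CC1(C)OB(OC1(C)C)B1OC(C)(C)C(C)(C)O1; sodium perborate NaBO3, [Na+].[O-]OB=O
Why: Copper-catalysed conjugate borylation should go 1,6 because the β-carbon C8 is fully substituted; Cu–B adds to C6 from the convex face anti to the C5–C4 bond, DBU moves the alkene into conjugation while boron (no leaving group) is still on C6, and oxidation with retention gives the 6β-alcohol.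

**Step 9**
Reactants: 17 hydroxy enone
Product: 18 2β-(triethylsilyloxy)dauc-8-ene-4α,6β,10α-triol
Conditions: NaBH4, CeCl3·7H2O, MeOH, −40 °C
Reagents that add atoms: none
Why: Luche 1,2-reduction; hydride is expected to reach C10 from the face of the small C1 methyl, anti to the bulkier C2 arm, giving the 10α-allylic alcohol.

**Step 10**
Reactants: 18 allylic alcohol
Product: 19 8α,9α-epoxy-2β-(triethylsilyloxy)daucane-4α,6β,10α-triol
Conditions: VO(acac)2 (5 mol %), t-BuOOH (decane), CH2Cl2, 0 °C → rt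
Reagents that add atoms: tert-butyl hydroperoxide, CC(C)(C)OO
Why: Vanadium-catalysed hydroxyl-directed epoxidation (Sharpless–Michaelson) delivers oxygen syn to the allylic 10α-hydroxyl, setting C8 and C9 as the α-epoxide.

**Step 11**
Reactants: 19 epoxy triol; 20 angelic acid [(Z)-2-methylbut-2-enoic acid]
Product: 22 6β,10α-bis(angeloyloxy)-8α,9α-epoxy-2β-(triethylsilyloxy)daucan-4α-ol, via C6 monoangelate 21 (not isolated)
Conditions: 20 (6 equiv), 2,4,6-trichlorobenzoyl chloride (6 equiv), Et3N, toluene, rt, filter; then 19, toluene, 75 °C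
Reagents that add atoms: none
Why: Yamaguchi-type mixed-anhydride esterification without DMAP (Hartmann protocol) acylates both secondary alcohols with retention of the (Z)-geometry; the tertiary 4-OH does not react and C2 is masked as its silyl ether.

**Step 12**
Reactants: 22 bis-angelate silyl ether
Product: 23 CNP0265715.3, (1S,2S,4R,5S,6S,8S,9R,10R)-8α,9α-epoxy-2β,4α-dihydroxy-5β-H-daucane-6β,10α-diyl bis[(Z)-2-methylbut-2-enoate]
Conditions: HF·pyridine, pyridine, THF, 0 °C
Reagents that add atoms: none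
Why: Buffered fluoride desilylation removes the triethylsilyl ether without touching the angelates, the epoxide or the tertiary alcohol.

**Compound list**
1 | 2-(propan-2-yl)oxirane (racemic) | CC(C)C1CO1 | starting material
2 | 1-propynyllithium | [Li]C#CC | starting material
3 | 2-methylhept-5-yn-3-ol (racemic) | CC#CCC(O)C(C)C | intermediate
4 | (E)-alkenylzirconocene chloride of 3, oxygen also bound to Cp2ZrCl | C/C(=C\CC(O[Zr](Cl)(C1C=CC=C1)C1C=CC=C1)C(C)C)[Zr](Cl)(C1C=CC=C1)C1C=CC=C1 | intermediate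
5 | (E)-6-iodo-2-methylhept-5-en-3-ol | C/C(I)=C\CC(O)C(C)C | intermediate
6 | 5-methylcyclohex-2-en-1-one (racemic) | CC1CC=CC(=O)C1 | starting material
7 | lithium (Z)-6-lithio-2-methylhept-5-en-3-olate | C/C([Li])=C\CC(O[Li])C(C)C | intermediate
8 | 1-[(E)-5-hydroxy-6-methylhept-2-en-2-yl]-5-methylcyclohex-2-en-1-ol (diastereomer mixture) | C/C(=C\CC(O)C(C)C)C1(O)C=CCC(C)C1 | intermediate
9 | 1-[(2R,3S)-3-(2-hydroxy-3-methylbutyl)-2-methyloxiran-2-yl]-5-methylcyclohex-2-en-1-ol | C[C@]1(O[C@H]1CC(O)C(C)C)C2(O)C=CCC(C)C2 | intermediate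
10 | 1-[(2S,3R)-3-(1-hydroxy-5-methylcyclohex-2-en-1-yl)-3-methyloxiran-2-yl]-3-methylbutan-2-one | C[C@]1(O[C@H]1CC(=O)C(C)C)C2(O)C=CCC(C)C2 | intermediate
11 | tertiary triethylsilyl ether of 10 | C[C@]1(O[C@H]1CC(=O)C(C)C)C2(O[Si](CC)(CC)CC)C=CCC(C)C2 | intermediate
12 | (2S)-2,6-dimethyl-2-[(1S)-4-methyl-3-oxo-1-(triethylsilyloxy)pentyl]cyclohept-3-en-1-one (C6 epimers) | CC(C)C(=O)C[C@H](O[Si](CC)(CC)CC)[C@]1(C)C=CCC(C)CC1=O | intermediate
13 | 4α-hydroxy-2β-(triethylsilyloxy)-5β-H-dauc-6-en-10-one (C8 epimers) | C1=CC(C)CC(=O)[C@@]2(C)[C@@H]1[C@](O)(C(C)C)C[C@@H]2O[Si](CC)(CC)CC | intermediate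
14 | 4α-hydroxy-2β-(triethylsilyloxy)-5β-H-dauca-6,8-dien-10-one | C1=CC(C)=CC(=O)[C@@]2(C)[C@@H]1[C@](O)(C(C)C)C[C@@H]2O[Si](CC)(CC)CC | intermediate
15 | 6β-(pinacolboryl)-4α-hydroxy-2β-(triethylsilyloxy)dauc-7-en-10-one | CC1(C)OB(OC1(C)C)[C@H]2C=C(C)CC(=O)[C@@]3(C)[C@@H]2[C@](O)(C(C)C)C[C@@H]3O[Si](CC)(CC)CC | intermediate
16 | 6β-(pinacolboryl)-4α-hydroxy-2β-(triethylsilyloxy)dauc-8-en-10-one | CC1(C)OB(OC1(C)C)[C@H]2CC(C)=CC(=O)[C@@]3(C)[C@@H]2[C@](O)(C(C)C)C[C@@H]3O[Si](CC)(CC)CC | intermediate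
17 | 4α,6β-dihydroxy-2β-(triethylsilyloxy)dauc-8-en-10-one | O[C@H]1CC(C)=CC(=O)[C@@]2(C)[C@@H]1[C@](O)(C(C)C)C[C@@H]2O[Si](CC)(CC)CC | intermediate
18 | 2β-(triethylsilyloxy)dauc-8-ene-4α,6β,10α-triol | O[C@H]1CC(C)=C[C@H](O)[C@@]2(C)[C@@H]1[C@](O)(C(C)C)C[C@@H]2O[Si](CC)(CC)CC | intermediate
19 | 8α,9α-epoxy-2β-(triethylsilyloxy)daucane-4α,6β,10α-triol | O[C@H]1C[C@]2(C)O[C@@H]2[C@H](O)[C@@]2(C)[C@@H]1[C@](O)(C(C)C)C[C@@H]2O[Si](CC)(CC)CC | intermediate
20 | angelic acid, (Z)-2-methylbut-2-enoic acid | C/C=C(/C)C(=O)O | starting material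
21 | 6β-angeloyloxy-8α,9α-epoxy-2β-(triethylsilyloxy)daucane-4α,10α-diol | C/C=C(/C)C(=O)O[C@H]1C[C@]2(C)O[C@@H]2[C@H](O)[C@@]2(C)[C@@H]1[C@](O)(C(C)C)C[C@@H]2O[Si](CC)(CC)CC | intermediate
22 | 6β,10α-bis(angeloyloxy)-8α,9α-epoxy-2β-(triethylsilyloxy)daucan-4α-ol | C/C=C(/C)C(=O)O[C@H]1C[C@]2(C)O[C@@H]2[C@H](OC(=O)/C(C)=C\C)[C@@]2(C)[C@@H]1[C@](O)(C(C)C)C[C@@H]2O[Si](CC)(CC)CC | intermediate
23 | CNP0265715.3, 6β,10α-bis(angeloyloxy)-8α,9α-epoxy-5β-H-daucane-2β,4α-diol | C/C=C(/C)C(=O)O[C@H]1C[C@]2(C)O[C@@H]2[C@H](OC(=O)/C(C)=C\C)[C@@]2(C)[C@@H]1[C@](O)(C(C)C)C[C@@H]2O | target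

**Total step count:** 12. **Longest linear sequence:** 12 steps (1/2 → 23); 6 and 20 enter as purchased materials.

**Three steps most likely to fail**

Step 6. The side-chain ketone could intercept the activated epoxide, the allylic silyl ether could ionise, and the ketone-ene closure onto a cis-disubstituted alkene may be slow or divert to chloride capture or pinacol-type shifts. Fallback (polar aldol closure instead of the ene reaction, setting out from 12 and returning at 17): quench after the first stage and isolate 12. Tsuji–Wacker oxidation (PdCl2, CuCl, O2, DMF/H2O) puts the new carbonyl on C6, distal to the quaternary centre, giving the cycloheptane-1,4-dione F1. A pyrrolidine/AcOH enamine aldol then closes C4–C5 to the cis-fused hydroxy diketone F2. Me4NBH(OAc)3 (AcOH/MeCN, −20 °C) reduces only the β-hydroxy ketone at C6 by internal delivery from the 4α-hydroxyl, giving the 1,3-anti 6β-alcohol F3. α-Selenation at C9 (LiN(i-Pr)2, PhSeBr, THF, −78 °C) gives the selenide F4, and H2O2/pyridine oxidation with syn-elimination delivers enone 17; steps 7 and 8 are then not needed.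

Step 8. The borylation may go 1,4 or from the wrong face. Fallback (epoxide route to the C6 oxygen, setting out from 14 and returning at 17): dimethyldioxirane (acetone, 0 °C) epoxidises the more electron-rich C6–C7 alkene of 14 from the convex face to give the epoxy enone F5. SmI2 (THF/MeOH, −78 °C) cleaves the allylic C7–O bond reductively to the 6β-hydroxy β,γ-enone F6, which catalytic DBU conjugates to 17.

Step 11. The neopentyl C10 hydroxyl next to the epoxide is hindered, and angelates isomerise to tiglates under forcing acylation. Fallback (build the Z-alkenes in place instead of transferring them, setting out from 19 and returning at 22): acylate both hydroxyls with 2-[bis(2,2,2-trifluoroethoxy)phosphoryl]propanoic acid (DCC, DMAP, CH2Cl2) to give the bis-phosphonate F7. Double Still–Gennari olefination with acetaldehyde (KN(SiMe3)2, 18-crown-6, THF, −78 °C) then forms both (Z)-2-methylbut-2-enoates, giving 22.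

**Further compounds**
F1 | step 6 | (2S)-2,6-dimethyl-2-[(1S)-4-methyl-3-oxo-1-(triethylsilyloxy)pentyl]cycloheptane-1,4-dione (C6 epimers) | CC(C)C(=O)C[C@H](O[Si](CC)(CC)CC)[C@]1(C)CC(=O)CC(C)CC1=O
F2 | step 6 | 4α-hydroxy-2β-(triethylsilyloxy)-5β-H-daucane-6,10-dione (C8 epimers) | O=C1CC(C)CC(=O)[C@@]2(C)[C@@H]1[C@](O)(C(C)C)C[C@@H]2O[Si](CC)(CC)CC
F3 | step 6 | 4α,6β-dihydroxy-2β-(triethylsilyloxy)-5β-H-daucan-10-one (C8 epimers) | O[C@H]1CC(C)CC(=O)[C@@]2(C)[C@@H]1[C@](O)(C(C)C)C[C@@H]2O[Si](CC)(CC)CC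
F4 | step 6 | 4α,6β-dihydroxy-9-(phenylselanyl)-2β-(triethylsilyloxy)-5β-H-daucan-10-one | O[C@H]1CC(C)C([Se]c3ccccc3)C(=O)[C@@]2(C)[C@@H]1[C@](O)(C(C)C)C[C@@H]2O[Si](CC)(CC)CC
F5 | step 8 | 6β,7β-epoxy-4α-hydroxy-2β-(triethylsilyloxy)-5β-H-dauc-8-en-10-one | O1[C@H]2[C@@H]1C(C)=CC(=O)[C@@]3(C)[C@@H]2[C@](O)(C(C)C)C[C@@H]3O[Si](CC)(CC)CC
F6 | step 8 | 4α,6β-dihydroxy-2β-(triethylsilyloxy)-5β-H-dauc-7-en-10-one | O[C@H]1C=C(C)CC(=O)[C@@]2(C)[C@@H]1[C@](O)(C(C)C)C[C@@H]2O[Si](CC)(CC)CC
F7 | step 11 | 6β,10α-bis{2-[bis(2,2,2-trifluoroethoxy)phosphoryl]propanoyloxy}-8α,9α-epoxy-2β-(triethylsilyloxy)daucan-4α-ol | CC(C(=O)O[C@H]1C[C@]2(C)O[C@@H]2[C@H](OC(=O)C(C)P(=O)(OCC(F)(F)F)OCC(F)(F)F)[C@@]2(C)[C@@H]1[C@](O)(C(C)C)C[C@@H]2O[Si](CC)(CC)CC)P(=O)(OCC(F)(F)F)OCC(F)(F)F
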